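## Retrosynthetic overview

- The strategy rests on C1 being the β-carbon of the C1=C10–C14HO enal inside the ten-membered carbocycle (C1–C10). With a phenylsulfonyl group on C1, that carbon can take up a C2 radical and then lose the sulfonyl group, which restores the enal.
- Ring order: the ten-membered carbocycle is closed first at C1–C2 (34 to 35). The α-methylene-γ-lactone (O6–C12) is closed second by oxidation of the 6,12-diol 37.
- Precursor 34 comes from a C6–C7 allylboration of enal 24 (C2–C6 and C15, from 2-butyne-1,4-diol) with allylboronate 14 (C7–C14 and C1, from L-tartrate).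
- C8 and C9 come from L-tartrate, and C6 and C7 from the chair allylboration. O8 and O9 are told apart by an O9,O14-silylene, and the side-chain centre comes from the (R)-acid.

Key step: step 25

Assumption: germacrane numbering (C1–C15) is used for all fragments, and 1, 8, 15 and 29 are taken as purchasable.

## Route

Step 1
Reactants: 1 dimethyl 2,3-O-isopropylidene-L-tartrate
Product: 3 methyl (4R,5S)-5-ethynyl-2,2-dimethyl-1,3-dioxolane-4-carboxylate, via formyl ester 2 (not isolated)
Conditions: i-Bu2AlH (1.0 equiv), CH2Cl2, −78 °C; then MeOH, K2CO3, dimethyl (1-diazo-2-oxopropyl)phosphonate, −78 °C to rt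
Reagents that add atoms: dimethyl (1-diazo-2-oxopropyl)phosphonate, COP(=O)(OC)C(=[N+]=[N-])C(C)=O
Why: Partial ester reduction followed in the same flask by Ohira–Bestmann homologation desymmetrises the C2-symmetric diester (C7 ester, C10≡C1 alkyne), and C8/C9 are safe because the trans-dioxolane is the thermodynamic epimer under K2CO3/MeOH.

Step 2
Reactants: 3 alkyne ester
Product: 4 (E)-β-iodovinyl sulfone ester (I on C10 trans to PhSO2 on C1)
Conditions: PhSO2Na, I2, EtOAc/H2O, visible light, rt
Reagents that add atoms: sodium benzenesulfinate, [Na+].[O-]S(=O)c1ccccc1; iodine, II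
Why: In this radical iodosulfonylation of a terminal alkyne the sulfonyl radical adds to the terminal C1 and iodine is transferred anti to C10, and it is run here because no other π bond is yet present.

Step 3
Reactants: 4 β-iodovinyl sulfone ester
Product: 5 C14 allylic alcohol (C9 cis to PhSO2)
Conditions: Bu3SnCH2OH, Pd2(dba)3 (2.5 mol %), AsPh3 (10 mol %), NMP, 60 °C
Reagents that add atoms: (tributylstannyl)methanol, CCCC[Sn](CCCC)(CCCC)CO
Why: Stille coupling of the activated vinyl iodide transfers CH2OH (C14) to C10 with retention, so C9 stays cis to the sulfonyl group.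

Step 4
Reactants: 5 C14 allylic alcohol
Product: 6 O14-TBS ether
Conditions: TBSCl, imidazole, CH2Cl2, 0 °C to rt
Reagents that add atoms: tert-butyldimethylsilyl chloride, CC(C)(C)[Si](C)(C)Cl
Why: Standard silylation masks the primary allylic alcohol before it can lactonise onto the C7 ester.

Step 5
Reactants: 6 O14-TBS ester
Product: 7 C7 aldehyde
Conditions: i-Bu2AlH (1.1 equiv), toluene, −78 °C; aq. potassium sodium tartrate
Reagents that add atoms: none
Why: Partial reduction of the α-alkoxy methyl ester stops at the chelated aluminium hemiacetal at −78 °C, and the vinyl sulfone, ketal and silyl ether are inert.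

Step 6
Reactants: 7 C7 aldehyde; 8 ethyl 2-(diethoxyphosphoryl)acrylate
Product: 10 (E)-enoate (C8 trans to CO2Et and cis to CH2OPMB), via sodium phosphonate 9 (not isolated)
Conditions: 4-MeOC6H4CH2OH, NaH, THF, 0 °C; 8; then 7, −78 °C to 0 °C
Reagents that add atoms: 4-methoxybenzyl alcohol, COc1ccc(CO)cc1; sodium hydride, [Na+].[H-] (sodium kept only in 9)
Why: In this tandem oxa-Michael addition/Horner–Wadsworth–Emmons olefination the alkoxide adds to 8 and the stabilised anion 9 olefinates 7 with the usual E preference of α-substituted phosphonoacetates, while the trans-dioxolane guards C8 against epimerisation.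

Step 7
Reactants: 10 (E)-enoate
Product: 11 C13 allylic alcohol
Conditions: i-Bu2AlH (2.5 equiv), CH2Cl2, −78 °C; aq. potassium sodium tartrate
Reagents that add atoms: none
Why: 1,2-Reduction of the enoate gives the allylic alcohol without touching the alkene geometry, the vinyl sulfone or the ethers.

Step 8
Reactants: 11 C13 allylic alcohol
Product: 13 C13 allylic chloride, via allylic mesylate 12 (not isolated)
Conditions: MsCl, 2,4,6-collidine, LiCl, DMF, 0 °C
Reagents that add atoms: methanesulfonyl chloride, CS(=O)(=O)Cl (kept only in 12); lithium chloride, [Li+].[Cl-]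
Why: Mesylation and in situ SN2 displacement by chloride convert the primary allylic alcohol without allylic transposition, so C8 stays trans to C13.

Step 9
Reactants: 13 allylic chloride
Product: 14 allyl pinacolboronate (C8 trans to CH2B)
Conditions: B2pin2, Pd2(dba)3 (2.5 mol %), THF, rt to 60 °C
Reagents that add atoms: bis(pinacolato)diboron, CC1(C)OB(OC1(C)C)B1OC(C)(C)C(C)(C)O1
Why: In this palladium-catalysed (Miyaura-type) borylation of an allylic chloride the C–B bond forms at the unhindered primary terminus faster than syn–anti exchange at the hindered C7 end, so the alkene geometry is kept.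

Step 10
Reactants: 15 2-butyne-1,4-diol
Product: 16 mono-TBDPS ether
Conditions: TBDPSCl (0.3 equiv), imidazole, THF/DMF, 0 °C to rt
Reagents that add atoms: tert-butyl(chloro)diphenylsilane, CC(C)(C)[Si](Cl)(c1ccccc1)c1ccccc1
Why: Statistical monosilylation of the symmetric diol used in excess installs an O15 group that outlasts every later acid step.

Step 11
Reactants: 16 mono-TBDPS ether
Product: 18 (Z)-4-(TBDPS-oxy)-3-iodobut-2-en-1-ol, via vinylalanate 17 (not isolated)
Conditions: NaAlH2(OCH2CH2OMe)2, THF, 0 °C to rt; then I2, −78 °C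
Reagents that add atoms: sodium bis(2-methoxyethoxy)aluminium hydride, [Na+].[AlH2-](OCCOC)OCCOC (kept only in 17); iodine, II
Why: Hydroxyl-directed trans-hydroalumination places aluminium on C4 in a five-membered alanate, and iodinolysis with retention puts iodine cis to C6, which fixes the ring-cis C4=C5 geometry.

Step 12
Reactants: 18 (Z)-vinyl iodide
Product: 19 (E)-dienol (vinyl group cis to C6)
Conditions: Bu3SnCH=CH2, PdCl2(MeCN)2 (5 mol %), DMF, rt
Reagents that add atoms: tributyl(vinyl)stannane, C=C[Sn](CCCC)(CCCC)CCCC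
Why: Stille vinylation with retention brings in C2 and C3 cis to C6.

Step 13
Reactants: 19 dienol
Product: 20 O6-TES ether
Conditions: TESCl, imidazole, CH2Cl2, 0 °C
Reagents that add atoms: chlorotriethylsilane, CC[Si](Cl)(CC)CC
Why: Standard silylation gives a temporary O6 group that step 16 can oxidise directly.

Step 14
Reactants: 20 diene TES ether
Product: 22 C2 primary alcohol, via alkyl-9-BBN 21 (not isolated)
Conditions: 9-BBN, THF, 0 °C to rt; then NaBO3·4H2O, H2O, rt
Reagents that add atoms: 9-borabicyclo[3.3.1]nonane, B1C2CCCC1CCC2 (kept only in 21); sodium perborate, [Na+].[Na+].O[B-]1(O)OO[B-](O)(O)OO1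
Why: In this hydroboration–oxidation the bulky borane takes only the monosubstituted end of the diene and leaves the trisubstituted C4=C5 bond, and perborate spares the silyl ethers.

Step 15
Reactants: 22 C2 alcohol
Product: 23 C2 primary iodide
Conditions: I2, PPh3, imidazole, CH2Cl2, 0 °C
Reagents that add atoms: iodine, II
Why: Buffered Appel iodination of the only free, primary alcohol.

Step 16
Reactants: 23 iodide TES ether
Product: 24 (E)-5-iodo-3-(TBDPS-oxymethyl)pent-2-enal (C3 cis to CHO)
Conditions: (COCl)2, DMSO, CH2Cl2, −78 °C to −40 °C; Et3N, −78 °C to 0 °C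
Reagents that add atoms: none
Why: In this Swern oxidation the activated DMSO first cleaves the primary allylic TES ether (oxidative desilylation), which avoids a free iodo alcohol that could close to a dihydropyran and leaves the TBDPS ether and the iodide alone.

Step 17
Reactants: 14 allyl pinacolboronate; 24 C2–C6 enal
Product: 25 acyclic C6 alcohol (C6–C7 bond and C11=C13 methylene formed)
Conditions: (S)-TRIP (10 mol %), 4 Å sieves, toluene, −30 °C to rt; aq. NaHCO3
Reagents that add atoms: none
Why: In this chiral-phosphoric-acid-catalysed allylboration through a closed chair, C8 trans to CH2B sits equatorial and gives the 6,7-anti pair (future trans-lactone), A(1,3) strain with the cis CH2OPMB group holds H8 in the alkene plane so the aldehyde arrives anti to the C8–C9 bond, and (S)-TRIP is chosen, by analogy with simple allyl and crotyl pinacolboronates, to reinforce the face that gives 6R.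

Step 18
Reactants: 25 C6 alcohol
Product: 26 O6-TBS ether
Conditions: TBSOTf, 2,6-lutidine, CH2Cl2, −78 °C to 0 °C
Reagents that add atoms: tert-butyldimethylsilyl triflate, CC(C)(C)[Si](C)(C)OS(=O)(=O)C(F)(F)F
Why: Triflate silylation covers the hindered secondary alcohol under non-nucleophilic conditions that leave the C2 iodide alone.

Step 19
Reactants: 26 O6-TBS ether
Product: 27 8,9,14-triol
Conditions: AcOH/H2O/THF (3:1:1), 45 °C
Reagents that add atoms: none
Why: Mild acid hydrolysis removes the ketal and the primary allylic TBS ether, whereas the hindered secondary TBS, the TBDPS and the PMB ethers are markedly more acid-stable.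

Step 20
Reactants: 27 triol
Product: 28 O9,O14-di-tert-butylsilylene with free O8–H
Conditions: t-Bu2Si(OTf)2 (1.05 equiv), 2,6-lutidine, CH2Cl2, −40 °C to 0 °C
Reagents that add atoms: di-tert-butylsilyl bis(triflate), CC(C)(C)[Si](OS(=O)(=O)C(F)(F)F)(OS(=O)(=O)C(F)(F)F)C(C)(C)C
Why: In this cyclic silylene formation the reagent takes the primary O14–H first and then closes the six-membered dioxasilinane onto O9 rather than a seven-membered ring onto O8, which tells O8 and O9 apart.

Step 21
Reactants: 28 O8 alcohol; 29 (R)-2-methylbutanoic acid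
Product: 30 O8 (R)-2-methylbutanoate
Conditions: DCC, DMAP (0.3 equiv), CH2Cl2, 0 °C to rt
Reagents that add atoms: none
Why: Steglich esterification of the only free hydroxyl, with substoichiometric DMAP to limit both epimerisation of the acid and alkylation by the iodide.

Step 22
Reactants: 30 silylene ester
Product: 31 9,14-diol
Conditions: HF·pyridine, pyridine, THF, 0 °C
Reagents that add atoms: none
Why: Buffered fluoride cleaves the cyclic silylene much faster than TBS or TBDPS ethers, and the acidic medium suppresses acyl migration.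

Step 23
Reactants: 31 9,14-diol
Product: 33 O9 acetate with free C14–OH, via cyclic orthoacetate 32 (not isolated)
Conditions: MeC(OMe)3, CSA (cat.), CH2Cl2, rt; then 80 % aq. AcOH, 0 °C
Reagents that add atoms: trimethyl orthoacetate, COC(C)(OC)OC; water, O
Why: In this cyclic orthoester formation and kinetic hydrolysis the opening releases the less hindered primary oxygen and leaves the acetate on the secondary O9.

Step 24
Reactants: 33 C14 alcohol
Product: 34 (E)-β-(phenylsulfonyl) enal with C2 iodide (cyclisation precursor)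
Conditions: Dess–Martin periodinane, CH2Cl2, 0 °C
Reagents that add atoms: none
Why: Dess–Martin oxidation unveils the acceptor in the last step under amine-free conditions, and 34 is used at once.

Step 25
Reactants: 34 iodide β-sulfonyl enal
Product: 35 ten-membered C14 enal diester (O6 TBS, O12 PMB, O15 TBDPS)
Conditions: 4CzIPN (5 mol %), i-Pr2NEt (5 equiv), degassed MeCN (2 mM), blue LEDs (450 nm), rt
Reagents that add atoms: none
Why: Proposed new method: excited 4CzIPN oxidises i-Pr2NEt, the derived α-aminoalkyl radical abstracts iodine from C2, the nucleophilic primary C2 radical adds to C1 to give the formyl-stabilised tertiary C10 radical, β-scission of C1–S expels the sulfonyl radical and restores C1=C10, and reduced 4CzIPN turns that radical into sulfinate. The closest known reaction types are intermolecular radical alkenylation by addition–fragmentation on β-sulfonyl acrylates and vinyl sulfones and endo-mode radical macrocyclisation onto electron-poor alkenes, and their combination in a ten-membered closure has not been shown. The carbocycle closes in a 10-endo-trig mode, helped by high dilution, by the cis C4=C5 bond that turns the C2–C3 arm back toward the chain, and by polarity matching of radical and acceptor. No stereocentre is formed and C6–C9 are not touched. The step needs attack at C1 and not at C10, which the fully substituted C10 and the radical-stabilising formyl group secure, and it needs CHO trans to C2 (the ring-cis enal), which is the thermodynamic 2-substituted enal reached through the common C10 radical and, if needed, through reversible conjugate addition of the released sulfinate. A photocatalyst whose excited state is an oxidant rather than a strong reductant and a hindered amine are chosen so that neither electron transfer nor amine addition consumes the acceptor, and the 2-(alkoxymethyl)allyl group on C7 is no radical trap, which is why the lactone is closed later.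

Step 26
Reactants: 35 macrocyclic enal
Product: 36 C12 allylic alcohol
Conditions: DDQ (1.3 equiv), CH2Cl2/pH 7 buffer, 0 °C
Reagents that add atoms: none
Why: Oxidative PMB cleavage is neutral and leaves the enal, the esters and the silyl ethers.

Step 27
Reactants: 36 C12 alcohol
Product: 37 6,12-diol
Conditions: 48 % aq. HF, MeCN, 0 °C
Reagents that add atoms: none
Why: Acidic fluoride desilylation removes the secondary TBS ether, while the far more acid-stable primary TBDPS ether keeps O15 covered for the oxidation.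

Step 28
Reactants: 37 6,12-diol
Product: 40 O15-TBDPS α-methylene-γ-lactone, via hydroxy enal 38 (not isolated), via lactol 39 (not isolated)
Conditions: TEMPO (0.2 equiv), PhI(OAc)2 (2.5 equiv), CH2Cl2, rt
Reagents that add atoms: none
Why: In this oxidative lactonisation of a 1,4-diol the oxoammonium salt takes the primary allylic C12–OH in preference to the secondary C6–OH, the aldehyde is trapped by O6 as a lactol and oxidised again, and the C14 enal is not affected, so no acetal protection is needed.

Step 29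
Reactants: 40 silyl lactone
Product: 41 CNP0247637.4
Conditions: HF·pyridine, pyridine, THF, rt
Reagents that add atoms: none
Why: Buffered fluoride desilylation frees C15–OH without base, so the α-methylene lactone, the enal and both esters survive.

## Compound list

1 | dimethyl (4R,5R)-2,2-dimethyl-1,3-dioxolane-4,5-dicarboxylate | COC(=O)[C@@H]1OC(C)(C)O[C@H]1C(=O)OC | starting material
2 | methyl (4R,5R)-5-formyl-2,2-dimethyl-1,3-dioxolane-4-carboxylate | COC(=O)[C@@H]1OC(C)(C)O[C@H]1C=O | intermediate
3 | methyl (4R,5S)-5-ethynyl-2,2-dimethyl-1,3-dioxolane-4-carboxylate | COC(=O)[C@@H]1OC(C)(C)O[C@H]1C#C | intermediate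
4 | methyl (4R,5R)-5-[(E)-1-iodo-2-(phenylsulfonyl)ethenyl]-2,2-dimethyl-1,3-dioxolane-4-carboxylate | COC(=O)[C@@H]1OC(C)(C)O[C@H]1/C(I)=C\S(=O)(=O)c1ccccc1 | intermediate
5 | methyl (4R,5S)-5-[(Z)-3-hydroxy-1-(phenylsulfonyl)prop-1-en-2-yl]-2,2-dimethyl-1,3-dioxolane-4-carboxylate | COC(=O)[C@@H]1OC(C)(C)O[C@H]1/C(CO)=C\S(=O)(=O)c1ccccc1 | intermediate
6 | O14-TBS ether of 5 | COC(=O)[C@@H]1OC(C)(C)O[C@H]1/C(CO[Si](C)(C)C(C)(C)C)=C\S(=O)(=O)c1ccccc1 | intermediate
7 | C7 aldehyde (8,9-O-isopropylidene, O14-TBS, Z-vinyl sulfone) | O=C[C@@H]1OC(C)(C)O[C@H]1/C(CO[Si](C)(C)C(C)(C)C)=C\S(=O)(=O)c1ccccc1 | intermediate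
8 | ethyl 2-(diethoxyphosphoryl)acrylate | C=C(C(=O)OCC)P(=O)(OCC)OCC | starting material
9 | sodium salt of ethyl 2-(diethoxyphosphoryl)-3-[(4-methoxybenzyl)oxy]propanoate | [Na+].CCOC(=O)[C-](COCc1ccc(OC)cc1)P(=O)(OCC)OCC | intermediate
10 | (E)-enoate, C13 ethyl ester, C8 cis to CH2OPMB | CCOC(=O)/C(COCc1ccc(OC)cc1)=C/[C@@H]1OC(C)(C)O[C@H]1/C(CO[Si](C)(C)C(C)(C)C)=C\S(=O)(=O)c1ccccc1 | intermediate
11 | C13 allylic alcohol, C8 trans to C13 | OC/C(COCc1ccc(OC)cc1)=C/[C@@H]1OC(C)(C)O[C@H]1/C(CO[Si](C)(C)C(C)(C)C)=C\S(=O)(=O)c1ccccc1 | intermediate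
12 | C13 allylic mesylate | CS(=O)(=O)OC/C(COCc1ccc(OC)cc1)=C/[C@@H]1OC(C)(C)O[C@H]1/C(CO[Si](C)(C)C(C)(C)C)=C\S(=O)(=O)c1ccccc1 | intermediate
13 | C13 allylic chloride | ClC/C(COCc1ccc(OC)cc1)=C/[C@@H]1OC(C)(C)O[C@H]1/C(CO[Si](C)(C)C(C)(C)C)=C\S(=O)(=O)c1ccccc1 | intermediate
14 | C13 allyl pinacolboronate, C8 trans to CH2B | CC1(C)OB(C/C(COCc2ccc(OC)cc2)=C/[C@@H]2OC(C)(C)O[C@H]2/C(CO[Si](C)(C)C(C)(C)C)=C\S(=O)(=O)c2ccccc2)OC1(C)C | intermediate
15 | 2-butyne-1,4-diol | OCC#CCO | starting material
16 | 4-(tert-butyldiphenylsilyloxy)but-2-yn-1-ol | OCC#CCO[Si](c1ccccc1)(c1ccccc1)C(C)(C)C | intermediate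
17 | sodium five-membered alkoxy vinylalanate (Al on C4) | [Na+].COCCO[Al-]1(OCCOC)OCC=C1CO[Si](c2ccccc2)(c2ccccc2)C(C)(C)C | intermediate
18 | (Z)-4-(tert-butyldiphenylsilyloxy)-3-iodobut-2-en-1-ol | OC/C=C(\I)CO[Si](c1ccccc1)(c1ccccc1)C(C)(C)C | intermediate
19 | (E)-3-[(tert-butyldiphenylsilyloxy)methyl]penta-2,4-dien-1-ol | OC/C=C(\C=C)CO[Si](c1ccccc1)(c1ccccc1)C(C)(C)C | intermediate
20 | O6-TES ether of 19 | CC[Si](CC)(CC)OC/C=C(\C=C)CO[Si](c1ccccc1)(c1ccccc1)C(C)(C)C | intermediate
21 | C2 B-alkyl-9-BBN adduct of 20 | CC[Si](CC)(CC)OC/C=C(\CCB1C2CCCC1CCC2)CO[Si](c1ccccc1)(c1ccccc1)C(C)(C)C | intermediate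
22 | C2 primary alcohol (O6 TES, O15 TBDPS, C3 cis to C6) | CC[Si](CC)(CC)OC/C=C(\CCO)CO[Si](c1ccccc1)(c1ccccc1)C(C)(C)C | intermediate
23 | C2 primary iodide (O6 TES, O15 TBDPS) | CC[Si](CC)(CC)OC/C=C(\CCI)CO[Si](c1ccccc1)(c1ccccc1)C(C)(C)C | intermediate
24 | (E)-3-[(tert-butyldiphenylsilyloxy)methyl]-5-iodopent-2-enal | O=C/C=C(\CCI)CO[Si](c1ccccc1)(c1ccccc1)C(C)(C)C | intermediate
25 | acyclic C6 alcohol (6R, 6,7-anti; C2 iodide, O15 TBDPS, O12 PMB, 8,9-O-isopropylidene, O14 TBS, Z-vinyl sulfone) | ICC/C(CO[Si](c1ccccc1)(c1ccccc1)C(C)(C)C)=C\[C@@H](O)[C@H](C(=C)COCc1ccc(OC)cc1)[C@@H]1OC(C)(C)O[C@H]1/C(CO[Si](C)(C)C(C)(C)C)=C\S(=O)(=O)c1ccccc1 | intermediate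
26 | O6-TBS ether of 25 | ICC/C(CO[Si](c1ccccc1)(c1ccccc1)C(C)(C)C)=C\[C@@H](O[Si](C)(C)C(C)(C)C)[C@H](C(=C)COCc1ccc(OC)cc1)[C@@H]1OC(C)(C)O[C@H]1/C(CO[Si](C)(C)C(C)(C)C)=C\S(=O)(=O)c1ccccc1 | intermediate
27 | 8,9,14-triol | ICC/C(CO[Si](c1ccccc1)(c1ccccc1)C(C)(C)C)=C\[C@@H](O[Si](C)(C)C(C)(C)C)[C@H](C(=C)COCc1ccc(OC)cc1)[C@H](O)[C@@H](O)/C(CO)=C\S(=O)(=O)c1ccccc1 | intermediate
28 | O9,O14-di-tert-butylsilylene, O8–H free | ICC/C(CO[Si](c1ccccc1)(c1ccccc1)C(C)(C)C)=C\[C@@H](O[Si](C)(C)C(C)(C)C)[C@H](C(=C)COCc1ccc(OC)cc1)[C@H](O)[C@H]1O[Si](C(C)(C)C)(C(C)(C)C)OC/C1=C/S(=O)(=O)c1ccccc1 | intermediate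
29 | (R)-2-methylbutanoic acid | CC[C@@H](C)C(=O)O | starting material
30 | O8 (R)-2-methylbutanoate of 28 | ICC/C(CO[Si](c1ccccc1)(c1ccccc1)C(C)(C)C)=C\[C@@H](O[Si](C)(C)C(C)(C)C)[C@H](C(=C)COCc1ccc(OC)cc1)[C@H](OC(=O)[C@H](C)CC)[C@H]1O[Si](C(C)(C)C)(C(C)(C)C)OC/C1=C/S(=O)(=O)c1ccccc1 | intermediate
31 | 9,14-diol O8 ester | ICC/C(CO[Si](c1ccccc1)(c1ccccc1)C(C)(C)C)=C\[C@@H](O[Si](C)(C)C(C)(C)C)[C@H](C(=C)COCc1ccc(OC)cc1)[C@H](OC(=O)[C@H](C)CC)[C@@H](O)/C(CO)=C\S(=O)(=O)c1ccccc1 | intermediate
32 | O9,O14 cyclic methyl orthoacetate (orthoester carbon unassigned) | ICC/C(CO[Si](c1ccccc1)(c1ccccc1)C(C)(C)C)=C\[C@@H](O[Si](C)(C)C(C)(C)C)[C@H](C(=C)COCc1ccc(OC)cc1)[C@H](OC(=O)[C@H](C)CC)[C@H]1OC(C)(OC)OC/C1=C/S(=O)(=O)c1ccccc1 | intermediate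
33 | O9 acetate, O8 ester, C14–OH free | ICC/C(CO[Si](c1ccccc1)(c1ccccc1)C(C)(C)C)=C\[C@@H](O[Si](C)(C)C(C)(C)C)[C@H](C(=C)COCc1ccc(OC)cc1)[C@H](OC(=O)[C@H](C)CC)[C@@H](OC(C)=O)/C(CO)=C\S(=O)(=O)c1ccccc1 | intermediate
34 | cyclisation precursor: C2 iodide, (E)-(phenylsulfonyl)methylene enal at C10 (sulfonyl trans to CHO) | ICC/C(CO[Si](c1ccccc1)(c1ccccc1)C(C)(C)C)=C\[C@@H](O[Si](C)(C)C(C)(C)C)[C@H](C(=C)COCc1ccc(OC)cc1)[C@H](OC(=O)[C@H](C)CC)[C@@H](OC(C)=O)/C(C=O)=C\S(=O)(=O)c1ccccc1 | intermediate
35 | ten-membered C14 enal diester (both ring alkenes ring-cis; O6 TBS, O12 PMB, O15 TBDPS) | CC(C)(C)[Si](C)(C)O[C@@H]1/C=C(/CO[Si](c2ccccc2)(c2ccccc2)C(C)(C)C)CC/C=C(/C=O)[C@H](OC(C)=O)[C@@H](OC(=O)[C@H](C)CC)[C@H]1C(=C)COCc1ccc(OC)cc1 | intermediate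
36 | C12 allylic alcohol (O6 TBS, O15 TBDPS) | CC(C)(C)[Si](C)(C)O[C@@H]1/C=C(/CO[Si](c2ccccc2)(c2ccccc2)C(C)(C)C)CC/C=C(/C=O)[C@H](OC(C)=O)[C@@H](OC(=O)[C@H](C)CC)[C@H]1C(=C)CO | intermediate
37 | 6,12-diol (O15 TBDPS) | O[C@@H]1/C=C(/CO[Si](c2ccccc2)(c2ccccc2)C(C)(C)C)CC/C=C(/C=O)[C@H](OC(C)=O)[C@@H](OC(=O)[C@H](C)CC)[C@H]1C(=C)CO | intermediate
38 | 6-hydroxy C12 enal | O[C@@H]1/C=C(/CO[Si](c2ccccc2)(c2ccccc2)C(C)(C)C)CC/C=C(/C=O)[C@H](OC(C)=O)[C@@H](OC(=O)[C@H](C)CC)[C@H]1C(=C)C=O | intermediate
39 | 6,12-lactol (C12 unassigned) | C=C1C(O)O[C@@H]2/C=C(/CO[Si](c3ccccc3)(c3ccccc3)C(C)(C)C)CC/C=C(/C=O)[C@H](OC(C)=O)[C@@H](OC(=O)[C@H](C)CC)[C@@H]12 | intermediate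
40 | O15-TBDPS ether of the target lactone | C=C1C(=O)O[C@@H]2/C=C(/CO[Si](c3ccccc3)(c3ccccc3)C(C)(C)C)CC/C=C(/C=O)[C@H](OC(C)=O)[C@@H](OC(=O)[C@H](C)CC)[C@@H]12 | intermediate
41 | CNP0247637.4 (6R,7S,8S,9S; side chain R) | C=C1C(=O)O[C@@H]2/C=C(/CO)CC/C=C(/C=O)[C@H](OC(C)=O)[C@@H](OC(=O)[C@H](C)CC)[C@@H]12 | target

## Step count

- Total step count: 29.
- Longest linear sequence: 22 (steps 1–9 and 17–29).

## Steps most likely to fail

**1. Step 25 (key step).**
- The slow 10-endo closure may lose to hydrogen abstraction by the C2 radical from amine or solvent.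
- It may also lose to 1,5-hydrogen transfer from the allylic, oxygen-bearing C6–H.
- Reversible 3-exo closure onto C4=C5 could scramble that alkene.
- Electron transfer to the acceptor could cause desulfonylation.
- Intermolecular addition could give oligomers.

Fallback: it sets out from 34 and comes back at 35, and each operation is an established polar reaction. Stirring 34 with MeOH and Et3N exchanges the sulfonyl group for methoxy by addition–elimination. This gives the (E)-β-methoxy enal F1, a vinylogous formate ester. Slow addition of F1 to excess CrCl2 with catalytic cobalt phthalocyanine Co(C32H16N8) in DMF lets divalent chromium turn the C2 iodide into an alkylchromium reagent. That reagent adds to the formyl carbon in a Nozaki–Hiyama–Kishi-type macrocyclic carbonyl addition, which tolerates esters and silyl ethers. The product is the ten-membered carbinol F2, an epimer mixture at the carbinol carbon, with an exocyclic methoxymethylene group on C10. PPTS in wet acetone then ionises the allylic carbinol, water enters at the methoxymethylene carbon and methanol leaves (Stork–Danheiser-type transposition of a vinylogous ester). This gives the thermodynamic enal 35. The two one-carbon arms on C10 swap roles: the former formyl carbon ends as ring carbon C1 and the former C1 as C14.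

**2. Step 17.**
- Facial selectivity may be poor if the bias from C8 and the catalyst disagree.
- The hindered boronate may add so slowly that borotropic loss of alkene geometry erodes the 6,7-anti relationship.

Fallback: it sets out from 13 and comes back at 25, and it moves stereocontrol from an external catalyst to a covalently bound auxiliary. Borylation of 13 with bis(diisopropyl L-tartrate glycolato)diboron under the palladium conditions of step 9 gives the tartrate-modified allylboronate F3. Its more Lewis-acidic boron reacts with 24 without catalyst (4 Å sieves, toluene, −78 °C) under double asymmetric induction and gives 25.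

**3. Step 23.**
- The orthoester may open toward the primary acetate.
- Acyl groups may migrate (O9 to O14, or O8 to O9) during the acidic hydrolysis.

Fallback: it sets out from 31 and comes back at 33 and replaces the orthoester by a protect–acylate–release sequence. TESCl and 2,6-lutidine at −78 °C silylate only the primary hydroxyl and give the O14-TES ether F4. Ac2O, pyridine and catalytic DMAP acetylate O9 and give the acetate F5; the plain vinyl sulfone tolerates these amines. PPTS in MeOH/CH2Cl2 at 0 °C removes the primary TES group and gives 33.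

Further compounds
F1 | step 25 | (E)-β-methoxy enal analogue of 34 (OMe trans to CHO) | ICC/C(CO[Si](c1ccccc1)(c1ccccc1)C(C)(C)C)=C\[C@@H](O[Si](C)(C)C(C)(C)C)[C@H](C(=C)COCc1ccc(OC)cc1)[C@H](OC(=O)[C@H](C)CC)[C@@H](OC(C)=O)/C(C=O)=C\OC
F2 | step 25 | ten-membered carbinol with exocyclic methoxymethylene on C10 (carbinol carbon unassigned) | CC(C)(C)[Si](C)(C)O[C@@H]1/C=C(/CO[Si](c2ccccc2)(c2ccccc2)C(C)(C)C)CCC(O)/C(=C/OC)[C@H](OC(C)=O)[C@@H](OC(=O)[C@H](C)CC)[C@H]1C(=C)COCc1ccc(OC)cc1
F3 | step 17 | diisopropyl L-tartrate allylboronate analogue of 14 | CC(C)OC(=O)[C@@H]1OB(C/C(COCc2ccc(OC)cc2)=C/[C@@H]2OC(C)(C)O[C@H]2/C(CO[Si](C)(C)C(C)(C)C)=C\S(=O)(=O)c2ccccc2)O[C@H]1C(=O)OC(C)C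
F4 | step 23 | O14-TES ether of 31 (O9–H free) | ICC/C(CO[Si](c1ccccc1)(c1ccccc1)C(C)(C)C)=C\[C@@H](O[Si](C)(C)C(C)(C)C)[C@H](C(=C)COCc1ccc(OC)cc1)[C@H](OC(=O)[C@H](C)CC)[C@@H](O)/C(CO[Si](CC)(CC)CC)=C\S(=O)(=O)c1ccccc1
F5 | step 23 | O9 acetate O14-TES ether | ICC/C(CO[Si](c1ccccc1)(c1ccccc1)C(C)(C)C)=C\[C@@H](O[Si](C)(C)C(C)(C)C)[C@H](C(=C)COCc1ccc(OC)cc1)[C@H](OC(=O)[C@H](C)CC)[C@@H](OC(C)=O)/C(CO[Si](CC)(CC)CC)=C\S(=O)(=O)c1ccccc1
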